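The route rests on disconnecting ring B of the 1-aryl-1,2-dihydronaphthalene across C4–C4a and C1–C8a. Ring A, fused through C4a and C8a with the C8 methoxy group next to C8a, is the imprint of a 3-methoxyaryne, and C1–C4 form a diene. One aryne Diels–Alder reaction therefore joins the two halves, closes ring B, fixes the ring A oxygenation pattern through the polarized triple bond and sets C1 under control of a camphorsultam. The precursors are a 2-silylaryl triflate made from vanillin and a 1-aryl-3-silyloxydiene bearing the acyl sultam on C2, made from veratraldehyde; C2 is then set trans by equilibration of the derived C3 ketone.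

Key step: step 9

Assumption: the (1S)-sultam is taken to lead to the (1S) configuration at C1; should the induction run the other way, the (1R)-sultam would be used with no other change.

Atom numbers C1–C9 and ring letters refer to the target numbered as a 1-aryl-1,2-dihydronaphthalene (C1 aryl, C2 bearing C9, C3 formyl, C7 OH, C8 OMe).

**Fragment A: the aryne precursor**

Step 1
Reactants: 1 vanillin
Product: 2 4-isopropoxy-3-methoxybenzaldehyde
Conditions: 2-bromopropane, K2CO3, DMF, 70 °C
Reagents that add atoms: 2-bromopropane, CC(C)Br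
Why: Williamson etherification of the phenoxide with a secondary bromide in a dipolar aprotic solvent should proceed cleanly, and the isopropyl ether later withstands organolithium, fluoride, hydride and amide bases.

Step 2
Reactants: 2 4-isopropoxy-3-methoxybenzaldehyde
Product: 4 4-isopropoxy-3-methoxyphenol, via aryl formate 3 (not isolated)
Conditions: mCPBA, CH2Cl2, 0 °C to rt; NaHCO3 wash; then K2CO3 (cat.), MeOH, rt
Reagents that add atoms: mCPBA (3-chloroperbenzoic acid), O=C(OO)c1cccc(Cl)c1
Why: Baeyer–Villiger (Dakin-type) oxidation of an electron-rich benzaldehyde proceeds with aryl migration to the formate, which is methanolysed to the phenol.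

Step 3
Reactants: 4 4-isopropoxy-3-methoxyphenol
Product: 5 4-isopropoxy-3-methoxyphenyl N-isopropylcarbamate
Conditions: i-PrNCO, Et3N (cat.), CH2Cl2, rt
Reagents that add atoms: isopropyl isocyanate, CC(C)N=C=O
Why: Amine-catalysed addition of the phenol to the isocyanate gives the carbamate that serves as a removable directing group for metalation.

Step 4
Reactants: 5 4-isopropoxy-3-methoxyphenyl N-isopropylcarbamate
Product: 9 4-isopropoxy-3-methoxy-2-(trimethylsilyl)phenyl N-isopropylcarbamate, via N-silyl carbamate 6 (not isolated), via aryllithium 7 (not isolated), via bis-silyl carbamate 8 (not isolated)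
Conditions: Me3SiOTf, TMEDA, Et2O, 0 °C to rt; n-BuLi, TMEDA, −78 °C; Me3SiCl, −78 °C to rt; aq. NaHSO4
Reagents that add atoms: chlorotrimethylsilane, C[Si](C)(C)Cl
Why: In a directed ortho-metalation the N–H is first masked by silylation, lithiation then occurs at the position flanked by the carbamate and methoxy oxygens (cooperative direction), C-silylation follows, and the N–Si bond is hydrolysed on work-up.

Step 5
Reactants: 9 4-isopropoxy-3-methoxy-2-(trimethylsilyl)phenyl N-isopropylcarbamate
Product: 11 4-isopropoxy-3-methoxy-2-(trimethylsilyl)phenyl trifluoromethanesulfonate, via silylphenol 10 (not isolated)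
Conditions: DBU, Et2NH, MeCN, 40 °C; then PhNTf2, rt
Reagents that add atoms: N-phenylbis(trifluoromethanesulfonimide), O=S(=O)(N(c1ccccc1)S(=O)(=O)C(F)(F)F)C(F)(F)F
Why: Base-induced E1cB loss of isopropyl isocyanate (scavenged by Et2NH) frees the phenoxide, which is O-sulfonylated in the same flask by the mild triflyl donor without disturbing the aryl–silicon bond.

**Fragment B: the diene**

Step 6
Reactants: 12 (1S)-2,10-camphorsultam; 13 2,2,6-trimethyl-4H-1,3-dioxin-4-one
Product: 15 (1S)-N-(3-oxobutanoyl)-2,10-camphorsultam, via acetylketene 14 (not isolated)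
Conditions: xylenes, 140 °C, acetone distilled off
Reagents that add atoms: none
Why: Thermal retro-[4+2] fragmentation of the dioxinone releases acetone and acetylketene, which is captured by the sultam N–H in a thermal acetoacetylation.

Step 7
Reactants: 15 (1S)-N-(3-oxobutanoyl)-2,10-camphorsultam; 16 veratraldehyde
Product: 17 (1S)-N-[(2Z)-2-acetyl-3-(3,4-dimethoxyphenyl)prop-2-enoyl]-2,10-camphorsultam
Conditions: piperidine (cat.), AcOH (cat.), toluene, 80 °C, 4 Å MS
Reagents that add atoms: none
Why: The Knoevenagel condensation is reversible and should settle on the (Z)-alkene, in which the aryl group is cis to the acyl sultam (twisted out of plane in any case) and trans to the coplanar acetyl group.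

Step 8
Reactants: 17 (1S)-N-[(2Z)-2-acetyl-3-(3,4-dimethoxyphenyl)prop-2-enoyl]-2,10-camphorsultam
Product: 18 (1S)-N-[(2Z)-3-(tert-butyldimethylsilyloxy)-2-(3,4-dimethoxybenzylidene)but-3-enoyl]-2,10-camphorsultam
Conditions: t-BuMe2SiOTf, Et3N, CH2Cl2, 0 °C
Reagents that add atoms: tert-butyldimethylsilyl triflate, CC(C)(C)[Si](C)(C)OS(=O)(=O)C(F)(F)F
Why: Soft enolisation of the methyl ketone, the only enolisable position, with silyl triflate and amine gives the 2-silyloxydiene with the alkene geometry untouched, so the aryl group sits on the outside of the diene terminus.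

**Key step**

Step 9
Reactants: 11 4-isopropoxy-3-methoxy-2-(trimethylsilyl)phenyl trifluoromethanesulfonate; 18 (1S)-N-[(2Z)-3-(tert-butyldimethylsilyloxy)-2-(3,4-dimethoxybenzylidene)but-3-enoyl]-2,10-camphorsultam
Product: 20 (1S)-N-{[(1S)-3-(tert-butyldimethylsilyloxy)-1-(3,4-dimethoxyphenyl)-7-isopropoxy-8-methoxy-1,4-dihydronaphthalen-2-yl]carbonyl}-2,10-camphorsultam, via aryne 19 (not isolated)
Conditions: CsF (slight excess over 11), MeCN/toluene 1:1, 25 °C, argon
Reagents that add atoms: none
Why: Fluoride attacks the trimethylsilyl group of 11 and triflate leaves, giving aryne 19, which adds to the s-cis diene 18 in an asynchronous [4+2] cycloaddition. The closest known reaction type is the Diels–Alder reaction of arynes from 2-silylaryl triflates with acyclic dienes, including dienes that carry a camphorsultam. Ring B is closed by the intermolecular cycloaddition itself, with C4–C4a and C1–C8a formed on one face of the diene and no separate cyclisation event. C1 is controlled by the sultam, whose acyl group is twisted out of the diene plane by the flanking aryl and silyloxyvinyl groups so that the sulfonyl and camphor units cover one face and the aryne should add to the other. The step needs regioselectivity and facial selectivity: the silyloxy-activated CH2 terminus (C4) should attack the aryne carbon remote from the methoxy group (C4a), because the methoxy group stabilises developing charge at C8a, and the outside position of the aryl group keeps the s-cis diene accessible. Fluoride is kept near stoichiometric and air is excluded to protect the enol ether and the doubly benzylic C1–H from desilylation and aromatisation.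

**From the adduct to the target**

Step 10
Reactants: 20 (1S)-N-{[(1S)-3-(tert-butyldimethylsilyloxy)-1-(3,4-dimethoxyphenyl)-7-isopropoxy-8-methoxy-1,4-dihydronaphthalen-2-yl]carbonyl}-2,10-camphorsultam
Product: 21 [(1S)-3-(tert-butyldimethylsilyloxy)-1-(3,4-dimethoxyphenyl)-7-isopropoxy-8-methoxy-1,4-dihydronaphthalen-2-yl]methanol
Conditions: LiAlH4, THF, −20 to 0 °C; aq. NaOH work-up
Reagents that add atoms: none
Why: LiAlH4 reduces the activated imide carbonyl of the N-acyl sultam to the primary alcohol (C9) and releases the auxiliary 12 for recovery, while the silyl enol ether and aryl ethers are inert to hydride and a basic work-up avoids ionisation of the allylic alcohol.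

Step 11
Reactants: 21 [(1S)-3-(tert-butyldimethylsilyloxy)-1-(3,4-dimethoxyphenyl)-7-isopropoxy-8-methoxy-1,4-dihydronaphthalen-2-yl]methanol
Product: 22 (1S)-3-(tert-butyldimethylsilyloxy)-2-[(tert-butyldimethylsilyloxy)methyl]-1-(3,4-dimethoxyphenyl)-7-isopropoxy-8-methoxy-1,4-dihydronaphthalene
Conditions: t-BuMe2SiCl, imidazole, CH2Cl2, 0 °C to rt
Reagents that add atoms: tert-butyldimethylsilyl chloride, CC(C)(C)[Si](C)(C)Cl
Why: Imidazole-mediated silylation protects the primary alcohol without acid or free alkoxide, so the neighbouring enol ether is neither hydrolysed nor induced to transfer its silyl group.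

Step 12
Reactants: 22 (1S)-3-(tert-butyldimethylsilyloxy)-2-[(tert-butyldimethylsilyloxy)methyl]-1-(3,4-dimethoxyphenyl)-7-isopropoxy-8-methoxy-1,4-dihydronaphthalene
Product: 24 (3S,4S)-3-[(tert-butyldimethylsilyloxy)methyl]-4-(3,4-dimethoxyphenyl)-6-isopropoxy-5-methoxy-3,4-dihydronaphthalen-2(1H)-one, via cis ketone 23 (not isolated)
Conditions: Bu4NF, AcOH, THF, 0 °C; work-up; then DBU (cat.), toluene, rt, argon
Reagents that add atoms: none
Why: Acetic-acid-buffered fluoride should cleave the enol silyl ether (enolate leaving group) far faster than the primary alkyl silyl ether and protonate C2, and catalytic DBU should then equilibrate the C2 epimers through the enolate to the trans ketone, in which the C1 aryl group, held pseudoaxial by the peri C8 methoxy group, and the C2 silyloxymethyl group lie anti, so C2 is set under thermodynamic control.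

Step 13
Reactants: 24 (3S,4S)-3-[(tert-butyldimethylsilyloxy)methyl]-4-(3,4-dimethoxyphenyl)-6-isopropoxy-5-methoxy-3,4-dihydronaphthalen-2(1H)-one
Product: 25 (3S,4S)-3-[(tert-butyldimethylsilyloxy)methyl]-4-(3,4-dimethoxyphenyl)-6-isopropoxy-5-methoxy-3,4-dihydronaphthalen-2-yl trifluoromethanesulfonate
Conditions: KN(SiMe3)2, THF, −78 °C; PhNTf2, −78 to 0 °C
Reagents that add atoms: N-phenylbis(trifluoromethanesulfonimide), O=S(=O)(N(c1ccccc1)S(=O)(=O)C(F)(F)F)C(F)(F)F
Why: Kinetic enolate formation at the benzylic C4 methylene, far more acidic and less hindered than the C2 methine, followed by O-sulfonylation should give the C3=C4 enol triflate, and since C2 is not deprotonated its configuration is kept and no β-elimination of the silyloxy group can start.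

Step 14
Reactants: 25 (3S,4S)-3-[(tert-butyldimethylsilyloxy)methyl]-4-(3,4-dimethoxyphenyl)-6-isopropoxy-5-methoxy-3,4-dihydronaphthalen-2-yl trifluoromethanesulfonate
Product: 26 (3R,4S)-3-[(tert-butyldimethylsilyloxy)methyl]-4-(3,4-dimethoxyphenyl)-6-isopropoxy-5-methoxy-3,4-dihydronaphthalene-2-carbaldehyde
Conditions: Pd(OAc)2 (cat.), dppp, CO (1 atm), Et3SiH, Et3N, DMF, 70 °C
Reagents that add atoms: carbon monoxide, [C-]#[O+]
Why: Palladium-catalysed reductive carbonylation (formylation) of the enol triflate proceeds by oxidative addition to zerovalent palladium, CO insertion and hydride transfer from the silane, placing the formyl group on C3 without touching C1 or C2.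

Step 15
Reactants: 26 (3R,4S)-3-[(tert-butyldimethylsilyloxy)methyl]-4-(3,4-dimethoxyphenyl)-6-isopropoxy-5-methoxy-3,4-dihydronaphthalene-2-carbaldehyde
Product: 27 vitekwangin B, (3R,4S)-4-(3,4-dimethoxyphenyl)-6-hydroxy-3-(hydroxymethyl)-5-methoxy-3,4-dihydronaphthalene-2-carbaldehyde
Conditions: BCl3, CH2Cl2, −78 to 0 °C; then aq. HCl, THF, rt
Reagents that add atoms: none
Why: BCl3 cleaves aryl isopropyl ethers (chloride capture of the secondary alkyl group) much faster than aryl methyl ethers and also opens the primary silyl ether, and the aqueous acid work-up hydrolyses the boron esters and any remaining silyl ether.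

**Compound list**

1 | vanillin | COc1cc(C=O)ccc1O | starting material
2 | 4-isopropoxy-3-methoxybenzaldehyde | COc1cc(C=O)ccc1OC(C)C | intermediate
3 | 4-isopropoxy-3-methoxyphenyl formate | COc1cc(OC=O)ccc1OC(C)C | intermediate
4 | 4-isopropoxy-3-methoxyphenol | COc1cc(O)ccc1OC(C)C | intermediate
5 | 4-isopropoxy-3-methoxyphenyl N-isopropylcarbamate | COc1cc(OC(=O)NC(C)C)ccc1OC(C)C | intermediate
6 | 4-isopropoxy-3-methoxyphenyl N-isopropyl-N-(trimethylsilyl)carbamate | COc1cc(OC(=O)N(C(C)C)[Si](C)(C)C)ccc1OC(C)C | intermediate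
7 | 2-lithio-4-isopropoxy-3-methoxyphenyl N-isopropyl-N-(trimethylsilyl)carbamate | COc1c([Li])c(OC(=O)N(C(C)C)[Si](C)(C)C)ccc1OC(C)C | intermediate
8 | 4-isopropoxy-3-methoxy-2-(trimethylsilyl)phenyl N-isopropyl-N-(trimethylsilyl)carbamate | COc1c([Si](C)(C)C)c(OC(=O)N(C(C)C)[Si](C)(C)C)ccc1OC(C)C | intermediate
9 | 4-isopropoxy-3-methoxy-2-(trimethylsilyl)phenyl N-isopropylcarbamate | COc1c([Si](C)(C)C)c(OC(=O)NC(C)C)ccc1OC(C)C | intermediate
10 | 4-isopropoxy-3-methoxy-2-(trimethylsilyl)phenol | COc1c([Si](C)(C)C)c(O)ccc1OC(C)C | intermediate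
11 | 4-isopropoxy-3-methoxy-2-(trimethylsilyl)phenyl trifluoromethanesulfonate | CC(C)Oc1ccc(OS(=O)(=O)C(F)(F)F)c([Si](C)(C)C)c1OC | intermediate
12 | (1S)-2,10-camphorsultam | CC1(C)[C@@H]2CC[C@]13CS(=O)(=O)N[C@@H]3C2 | starting material
13 | 2,2,6-trimethyl-4H-1,3-dioxin-4-one | CC1=CC(=O)OC(C)(C)O1 | starting material
14 | acetylketene | CC(=O)C=C=O | intermediate
15 | (1S)-N-(3-oxobutanoyl)-2,10-camphorsultam | CC1(C)[C@@H]2CC[C@]13CS(=O)(=O)N(C(=O)CC(C)=O)[C@@H]3C2 | intermediate
16 | veratraldehyde | COc1ccc(C=O)cc1OC | starting material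
17 | (1S)-N-[(2Z)-2-acetyl-3-(3,4-dimethoxyphenyl)prop-2-enoyl]-2,10-camphorsultam | CC1(C)[C@@H]2CC[C@]13CS(=O)(=O)N(C(=O)/C(C(C)=O)=C\c4ccc(OC)c(OC)c4)[C@@H]3C2 | intermediate
18 | (1S)-N-[(2Z)-3-(tert-butyldimethylsilyloxy)-2-(3,4-dimethoxybenzylidene)but-3-enoyl]-2,10-camphorsultam | CC1(C)[C@@H]2CC[C@]13CS(=O)(=O)N(C(=O)/C(C(=C)O[Si](C)(C)C(C)(C)C)=C\c4ccc(OC)c(OC)c4)[C@@H]3C2 | intermediate
19 | 4-isopropoxy-3-methoxybenzyne (1,2-didehydro-3-methoxy-4-isopropoxybenzene) | COC1=C(OC(C)C)C=CC#C1 | intermediate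
20 | (1S)-N-{[(1S)-3-(tert-butyldimethylsilyloxy)-1-(3,4-dimethoxyphenyl)-7-isopropoxy-8-methoxy-1,4-dihydronaphthalen-2-yl]carbonyl}-2,10-camphorsultam | CC1(C)[C@@H]2CC[C@]13CS(=O)(=O)N(C(=O)C4=C(O[Si](C)(C)C(C)(C)C)Cc5ccc(OC(C)C)c(OC)c5[C@@H]4c4ccc(OC)c(OC)c4)[C@@H]3C2 | intermediate
21 | [(1S)-3-(tert-butyldimethylsilyloxy)-1-(3,4-dimethoxyphenyl)-7-isopropoxy-8-methoxy-1,4-dihydronaphthalen-2-yl]methanol | OCC1=C(O[Si](C)(C)C(C)(C)C)Cc2ccc(OC(C)C)c(OC)c2[C@@H]1c1ccc(OC)c(OC)c1 | intermediate
22 | (1S)-3-(tert-butyldimethylsilyloxy)-2-[(tert-butyldimethylsilyloxy)methyl]-1-(3,4-dimethoxyphenyl)-7-isopropoxy-8-methoxy-1,4-dihydronaphthalene | CC(C)(C)[Si](C)(C)OCC1=C(O[Si](C)(C)C(C)(C)C)Cc2ccc(OC(C)C)c(OC)c2[C@@H]1c1ccc(OC)c(OC)c1 | intermediate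
23 | (3R,4S)-3-[(tert-butyldimethylsilyloxy)methyl]-4-(3,4-dimethoxyphenyl)-6-isopropoxy-5-methoxy-3,4-dihydronaphthalen-2(1H)-one (cis epimer) | COc1ccc([C@H]2c3c(ccc(OC(C)C)c3OC)CC(=O)[C@H]2CO[Si](C)(C)C(C)(C)C)cc1OC | intermediate
24 | (3S,4S)-3-[(tert-butyldimethylsilyloxy)methyl]-4-(3,4-dimethoxyphenyl)-6-isopropoxy-5-methoxy-3,4-dihydronaphthalen-2(1H)-one (trans) | COc1ccc([C@H]2c3c(ccc(OC(C)C)c3OC)CC(=O)[C@@H]2CO[Si](C)(C)C(C)(C)C)cc1OC | intermediate
25 | (3S,4S)-3-[(tert-butyldimethylsilyloxy)methyl]-4-(3,4-dimethoxyphenyl)-6-isopropoxy-5-methoxy-3,4-dihydronaphthalen-2-yl trifluoromethanesulfonate | COc1ccc([C@H]2c3c(ccc(OC(C)C)c3OC)C=C(OS(=O)(=O)C(F)(F)F)[C@@H]2CO[Si](C)(C)C(C)(C)C)cc1OC | intermediate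
26 | (3R,4S)-3-[(tert-butyldimethylsilyloxy)methyl]-4-(3,4-dimethoxyphenyl)-6-isopropoxy-5-methoxy-3,4-dihydronaphthalene-2-carbaldehyde | COc1ccc([C@H]2c3c(ccc(OC(C)C)c3OC)C=C(C=O)[C@@H]2CO[Si](C)(C)C(C)(C)C)cc1OC | intermediate
27 | vitekwangin B, (3R,4S)-4-(3,4-dimethoxyphenyl)-6-hydroxy-3-(hydroxymethyl)-5-methoxy-3,4-dihydronaphthalene-2-carbaldehyde | COc1ccc([C@H]2c3c(ccc(O)c3OC)C=C(C=O)[C@@H]2CO)cc1OC | target

**Step count and risks**

Total step count: 15. Longest linear sequence: 12 steps (vanillin through steps 1–5 and 9–15); the diene branch adds steps 6–8.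

Steps most likely to fail:

Step 9. Fluoride may cleave the silyl enol ether of diene 18 or of adduct 20 faster than it liberates the aryne, after which the free β-dicarbonyl enolate would consume the aryne; the facial bias of the twisted acyl sultam may also be incomplete. The fallback generates the same aryne without fluoride by halogen–magnesium exchange. It sets out from aryllithium 7 and returns at 20. Quenching 7 with iodine in place of Me3SiCl should give 2-iodo-4-isopropoxy-3-methoxyphenyl N-isopropyl-N-(trimethylsilyl)carbamate F1 and, after aqueous work-up, 2-iodo-4-isopropoxy-3-methoxyphenyl N-isopropylcarbamate F2. DBU/Et2NH and then PhNTf2, as in step 5, should give 2-iodo-4-isopropoxy-3-methoxyphenol F3 in the flask and from it 2-iodo-4-isopropoxy-3-methoxyphenyl triflate F4. Treating F4 with Me3SiCH2MgCl in THF at −78 °C in the presence of 18 should give 2-(chloromagnesio)-4-isopropoxy-3-methoxyphenyl triflate F5, which loses triflate to aryne 19; cycloaddition with 18 then gives 20 at low temperature, where the hindered Grignard reagent should exchange with the iodide faster than it attacks the acyl sultam.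

Step 12. Equilibration at C2 may stop short of a useful trans preference, or the base may trigger β-elimination of silanol from the enolisable ketone. The fallback fixes C2 at a stage where the substituent is much larger and never exposes the simple ketone to base. It sets out from 20 and returns at 24. Buffered Bu4NF/AcOH followed by Et3N should convert 20 into the trans β-keto acyl sultam F6, whose doubly activated C2 equilibrates readily and places the bulky acyl sultam anti to the aryl group. NaBH4 in MeOH/THF at −40 °C should give the β-hydroxy acyl sultam F7 (C3 carbinol epimers are immaterial), and LiAlH4 should give the diol F8 and recovered sultam. Selective silylation of the primary hydroxyl (t-BuMe2SiCl, imidazole, 0 °C) should give the mono-silyl ether F9, and Dess–Martin oxidation buffered with NaHCO3 should give 24, which is taken directly into step 13.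

Step 14. The vinylpalladium intermediate may capture hydride before CO insertion, reducing the triflate to the plain alkene, or the silane may over-reduce the enal. The fallback separates carbonylation from reduction. It sets out from 25 and returns at 26. Methoxycarbonylation (Pd(OAc)2, dppp, CO, MeOH, Et3N, DMF, 60 °C) should give the methyl ester F10; i-Bu2AlH in CH2Cl2 at −78 °C should give the allylic alcohol F11; MnO2 in CH2Cl2 should oxidise it to 26.

Further compounds
F1 | step 9 | 2-iodo-4-isopropoxy-3-methoxyphenyl N-isopropyl-N-(trimethylsilyl)carbamate | COc1c(I)c(OC(=O)N(C(C)C)[Si](C)(C)C)ccc1OC(C)C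
F2 | step 9 | 2-iodo-4-isopropoxy-3-methoxyphenyl N-isopropylcarbamate | COc1c(I)c(OC(=O)NC(C)C)ccc1OC(C)C
F3 | step 9 | 2-iodo-4-isopropoxy-3-methoxyphenol | COc1c(I)c(O)ccc1OC(C)C
F4 | step 9 | 2-iodo-4-isopropoxy-3-methoxyphenyl trifluoromethanesulfonate | COc1c(I)c(OS(=O)(=O)C(F)(F)F)ccc1OC(C)C
F5 | step 9 | 2-(chloromagnesio)-4-isopropoxy-3-methoxyphenyl trifluoromethanesulfonate | COc1c([Mg]Cl)c(OS(=O)(=O)C(F)(F)F)ccc1OC(C)C
F6 | step 12 | (1S)-N-{[(1S,2R)-1-(3,4-dimethoxyphenyl)-7-isopropoxy-8-methoxy-3-oxo-1,2,3,4-tetrahydronaphthalen-2-yl]carbonyl}-2,10-camphorsultam (1,2-trans) | CC1(C)[C@@H]2CC[C@]13CS(=O)(=O)N(C(=O)[C@H]4C(=O)Cc5ccc(OC(C)C)c(OC)c5[C@@H]4c4ccc(OC)c(OC)c4)[C@@H]3C2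
F7 | step 12 | (1S)-N-{[(1S,2R)-1-(3,4-dimethoxyphenyl)-3-hydroxy-7-isopropoxy-8-methoxy-1,2,3,4-tetrahydronaphthalen-2-yl]carbonyl}-2,10-camphorsultam (1,2-trans, C3 epimers) | CC1(C)[C@@H]2CC[C@]13CS(=O)(=O)N(C(=O)[C@H]4C(O)Cc5ccc(OC(C)C)c(OC)c5[C@@H]4c4ccc(OC)c(OC)c4)[C@@H]3C2
F8 | step 12 | (1S,2S)-1-(3,4-dimethoxyphenyl)-2-(hydroxymethyl)-7-isopropoxy-8-methoxy-1,2,3,4-tetrahydronaphthalen-3-ol (1,2-trans, C3 epimers, numbered as in the target) | COc1ccc([C@H]2c3c(ccc(OC(C)C)c3OC)CC(O)[C@@H]2CO)cc1OC
F9 | step 12 | (1S,2S)-2-[(tert-butyldimethylsilyloxy)methyl]-1-(3,4-dimethoxyphenyl)-7-isopropoxy-8-methoxy-1,2,3,4-tetrahydronaphthalen-3-ol (1,2-trans, C3 epimers, numbered as in the target) | COc1ccc([C@H]2c3c(ccc(OC(C)C)c3OC)CC(O)[C@@H]2CO[Si](C)(C)C(C)(C)C)cc1OC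
F10 | step 14 | methyl (3R,4S)-3-[(tert-butyldimethylsilyloxy)methyl]-4-(3,4-dimethoxyphenyl)-6-isopropoxy-5-methoxy-3,4-dihydronaphthalene-2-carboxylate | COc1ccc([C@H]2c3c(ccc(OC(C)C)c3OC)C=C(C(=O)OC)[C@@H]2CO[Si](C)(C)C(C)(C)C)cc1OC
F11 | step 14 | [(3R,4S)-3-[(tert-butyldimethylsilyloxy)methyl]-4-(3,4-dimethoxyphenyl)-6-isopropoxy-5-methoxy-3,4-dihydronaphthalen-2-yl]methanol | COc1ccc([C@H]2c3c(ccc(OC(C)C)c3OC)C=C(CO)[C@@H]2CO[Si](C)(C)C(C)(C)C)cc1OC
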